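Ring D of the ester-bearing half is cut at C14–C15 and C13–C18. A ring E silyloxydiene (C15=C16–C17=C18) and a (Z)-enyne dienophile (C13=C14) are joined beforehand by a mixed acetal between the C21 oxygen and the future C27 methyl carbon. Lewis-acid ionisation gives a tethered vinyl oxocarbenium ion; its cationic [4+2] cycloaddition forms both bonds at once and sets C13, C14 and C18, exploiting the C21 oxygen of ring E and the angular C27 carbon as tether anchors. Rings A, B and C are then grown from the C14 alkyne, and the 6-oxo catechol is oxidised and joined to tingenone by hetero-Diels–Alder reaction.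

Key step: step 10

Remarks: atom numbers are friedelane numbers of the target (unprimed for the methyl ester half, primed for the tingenone half); β is the face of the C9, C14 and C17 methyl groups. Compounds 1, 2, 9, 21 and tingenone (30) are assumed to be purchasable.

Step 1
Reactants: 1 methyl 2-methyl-3-oxopropanoate; 2 but-3-en-2-one
Product: 4 ring E ketol, methyl (1S,2R)-2-hydroxy-1-methyl-4-oxocyclohexane-1-carboxylate, via Michael adduct 3 (not isolated)
Conditions: cinchona catalyst QD-PHN (9-O-(9-phenanthryl)cupreidine, 10 mol %; its quinine-derived pseudo-enantiomer if the opposite sense is found), CH2Cl2, −24 °C; then pyrrolidine/AcOH (10 mol %), 0 °C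
Reagents that add atoms: none
Why: Cinchona-base catalysed Michael addition of the α-formyl ester sets the C20 quaternary centre under catalyst control, and the reversible intramolecular aldol addition of the methyl ketone to the non-enolisable aldehyde should settle on the ketol with the C21 hydroxyl cis to the ester (equatorial, hydrogen-bonded OH); a Robinson-type Michael/aldol sequence stopped before dehydration.

Step 2
Reactants: 4 ring E ketol
Product: 5 triethylsilyl ether of 4
Conditions: Et3SiCl, imidazole, DMF, 0 °C
Reagents that add atoms: chlorotriethylsilane, CC[Si](Cl)(CC)CC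
Why: Silylation masks the β-hydroxyl so that the strong base of the next step cannot trigger retro-aldol cleavage.

Step 3
Reactants: 5 triethylsilyl ether
Product: 6 C17=C18 enol triflate
Conditions: KN(SiMe3)2, THF, −78 °C; then PhNTf2
Reagents that add atoms: N-phenylbis(trifluoromethanesulfonimide), O=S(=O)(N(c1ccccc1)S(=O)(=O)C(F)(F)F)C(F)(F)F
Why: Kinetic deprotonation of a 3-silyloxy ketone should occur at the less hindered α-carbon remote from the oxygenated carbon (C18), and O-sulfonylation of that enolate fixes the C17=C18 double bond.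

Step 4
Reactants: 6 enol triflate
Product: 8 hydroxy enone, methyl (1S,6R)-4-acetyl-6-hydroxy-1-methylcyclohex-3-ene-1-carboxylate, via ethoxydiene 7 (not isolated)
Conditions: tributyl(1-ethoxyvinyl)stannane, Pd(PPh3)4 (5 mol %), LiCl, THF, 65 °C; then 1 M HCl, 20 °C
Reagents that add atoms: tributyl(1-ethoxyvinyl)stannane, CCCC[Sn](CCCC)(CCCC)C(=C)OCC; water, O
Why: Stille coupling of the enol triflate with the acetyl-anion equivalent, then acid hydrolysis of the enol ether and of the silyl ether, should give the conjugated methyl ketone with the free C21 hydroxyl.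

Step 5
Reactants: 9 3-acetyldihydrofuran-2(3H)-one
Product: 10 (Z)-enol triflate
Conditions: Tf2O, aq. LiOH, toluene, 5 °C
Reagents that add atoms: trifluoromethanesulfonic anhydride, O=S(=O)(OS(=O)(=O)C(F)(F)F)C(F)(F)F
Why: O-Sulfonylation of the lithium-chelated enolate of the β-keto lactone should give the enol triflate with the triflate cis to the lactone carbonyl, which fixes the geometry of the future C13=C14 bond.

Step 6
Reactants: 10 (Z)-enol triflate
Product: 11 (Z)-3-(pent-3-yn-2-ylidene)dihydrofuran-2(3H)-one
Conditions: propyne (THF solution), PdCl2(PPh3)2 (3 mol %), CuI (5 mol %), Et3N, THF, 20 °C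
Reagents that add atoms: propyne, CC#C
Why: Sonogashira coupling of a vinylogous acyl triflate proceeds with retention of alkene geometry, placing the propynyl group (C8, C9, C25) cis to the carbonyl carbon C27.

Step 7
Reactants: 11 alkylidene lactone
Product: 12 lactol, (Z)-3-(pent-3-yn-2-ylidene)tetrahydrofuran-2-ol
Conditions: iBu2AlH (1.1 equiv), CH2Cl2, −78 °C
Reagents that add atoms: none
Why: 1,2-Reduction of the lactone stops at the lactol because the aluminium hemiacetal is stable at low temperature.

Step 8
Reactants: 8 hydroxy enone; 12 lactol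
Product: 13 mixed acetal (both epimers at the acetal carbon)
Conditions: PPTS (10 mol %), 4 Å molecular sieves, CH2Cl2, 0 → 20 °C
Reagents that add atoms: none
Why: Acid-catalysed acetal exchange through the allyl-stabilised oxocarbenium ion of the lactol should attach it to the C21 hydroxyl as a 2-tetrahydrofuranyl ether; the configuration of the acetal carbon is irrelevant because it is ionised in step 10.

Step 9
Reactants: 13 mixed acetal
Product: 14 tert-butyldimethylsilyl dienol ether
Conditions: LiN(iPr)2, THF, −78 °C; then tBuMe2SiCl, DMPU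
Reagents that add atoms: tert-butylchlorodimethylsilane, CC(C)(C)[Si](C)(C)Cl
Why: Kinetic α′-deprotonation of the methyl ketone and O-silylation is the standard preparation of a semicyclic 2-silyloxydiene.

Step 10
Reactants: 14 silyl dienol ether
Product: 16 cage acetal, via tethered oxocarbenium triflate 15 (not isolated)
Conditions: Me3SiOTf (0.2 equiv), 2,6-di-tert-butyl-4-methylpyridine (0.3 equiv), CH2Cl2 (0.005 M), −78 → −40 °C
Reagents that add atoms: trimethylsilyl trifluoromethanesulfonate, C[Si](C)(C)OS(=O)(=O)C(F)(F)F (its atoms appear only in intermediate 15 and are released again)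
Why: The silyl triflate opens the 2-alkoxytetrahydrofuran acetal at its ring C–O bond to the acyclic, O21-bound vinyl oxocarbenium ion 15, in which C15 of the silyl dienol ether adds to C14 while the resulting enol ether carbon C13 closes onto C18 (asynchronous cationic [4+2], equivalent to a double Mukaiyama–Michael addition), and the new C27 oxocarbenium ion is recaptured by the silylated O11, returning the catalyst. The closest known reaction type is the ionic Diels–Alder reaction of α,β-unsaturated acetals through alkoxyallyl cations, run here intramolecularly in the way oxocarbenium tethers are used in silyl-modified Sakurai cyclisations. Ring D closes by the [4+2] mode, the temporary seven-membered C18–C13–C27–O21–C21 bridge closes with it (a 2-oxabicyclo[3.2.2]nonane over ring E), and the tetrahydrofuran re-forms by 5-exo capture. C18 is set by the tether, which can deliver the dienophile only to the α face that carries O21 (18β-H); C13 is set because the tether holds C27 endo under ring E (C27 α, C12 β); C14 follows from the (Z)-alkene geometry transferred suprafacially (propynyl α, methyl β, so C26 and C27 end up trans); the acetal carbon C27 is fixed by the cage. The step needs 1,4- instead of 1,2-attack on the oxocarbenium ion, the intramolecular path and retention of alkene geometry: C15 cannot reach C27 within the tether, high dilution and catalytic acid suppress the untethered cyclic oxocarbenium path, and low temperature with a hindered pyridine limits proton loss and C13–C14 rotation in the cation.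

Step 11
Reactants: 16 cage acetal
Product: 18 keto lactol, via methylated cage ketone 17 (not isolated)
Conditions: (Me2N)3S+ Me3SiF2− (TASF), MeI, THF, −78 → 0 °C; then 1 M HCl, THF, 20 °C
Reagents that add atoms: iodomethane, CI; water, O
Why: Fluoride unmasks the C16 enolate regiospecifically from the silyl enol ether and C-methylation at C17 can occur only on the β face because the α face is covered by the C13–C27–O21 bridge (17β-methyl, cis to 18β-H), after which aqueous acid hydrolyses the bicyclic acetal to the lactol and frees the C21 hydroxyl.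

Step 12
Reactants: 18 keto lactol
Product: 19 bis(tosylhydrazone)
Conditions: TsNHNH2 (3 equiv), AcOH (cat.), EtOH, 70 °C
Reagents that add atoms: p-toluenesulfonohydrazide, Cc1ccc(cc1)S(=O)(=O)NN
Why: The lactol should react through its open hydroxy-aldehyde form and the C16 ketone should condense as well (hydrazone formation), giving hydrazones at C27 and C16.

Step 13
Reactants: 19 bis(tosylhydrazone)
Product: 20 D/E-ring diol ester with the 13α-methyl group
Conditions: catecholborane, CHCl3, 0 °C; then NaOAc·3H2O, reflux
Reagents that add atoms: none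
Why: Reduction of tosylhydrazones with catecholborane (hydroboration of C=N, then loss of sulfinate and nitrogen) should turn C27 into the 13α-methyl group and C16 into a methylene under conditions that spare the ester and the alkyne.

Step 14
Reactants: 21 3,4-dimethoxy-2-methylbenzoic acid
Product: 23 β-keto sulfoxonium ylide, via acid chloride 22 (not isolated)
Conditions: (COCl)2, DMF (cat.), CH2Cl2; then Me3S(O)I, KOtBu, THF, 0 → 20 °C
Reagents that add atoms: oxalyl chloride, O=C(Cl)C(Cl)=O (chlorine only in 22); trimethylsulfoxonium iodide, C[S+](C)(C)=O.[I-]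
Why: Acylation of dimethylsulfoxonium methylide by the acid chloride (Corey–Chaykovsky ylide acylation) gives the stabilised ylide that carries C6, C7 and ring A.

Step 15
Reactants: 20 diol ester; 23 sulfoxonium ylide
Product: 24 naphthol (rings A and B aromatic, attached through C8 to C14)
Conditions: [RhCl2(C5Me5)]2 (5 mol %), AgSbF6 (20 mol %), NaOAc (30 mol %), 1,2-dichloroethane, 80 °C
Reagents that add atoms: none
Why: Ylide-directed rhodation of the only free ortho C–H (C10), alkyne insertion with the methyl-bearing carbon C9 bonding to the arene (the tertiary-alkyl-bearing carbon C8 stays on rhodium for steric reasons), then carbene formation with loss of dimethyl sulfoxide and ring closure, should give the 1-naphthol (rhodium-catalysed C–H annulation of sulfoxonium ylides with alkynes).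

Step 16
Reactants: 24 naphthol
Product: 25 dibromide (C7–Br and C11–Br)
Conditions: NBS (1.0 equiv), CH2Cl2, −40 °C; then PPh3, CBr4, 0 °C
Reagents that add atoms: N-bromosuccinimide, BrN1C(=O)CCC1=O; tetrabromomethane, BrC(Br)(Br)Br
Why: Electrophilic bromination should go to the free ortho position of the naphthol (C7), which blocks it for the next step, and the Appel reaction should then convert only the unhindered primary alcohol, not the neopentylic C21 alcohol.

Step 17
Reactants: 25 dibromide
Product: 26 7-bromo pentacyclic enone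
Conditions: Cs2CO3, DMF (0.01 M), 50 °C
Reagents that add atoms: none
Why: Intramolecular para-C-alkylation of the naphthoxide (alkylative dearomatisation) should close ring C through a chair transition state whose trans-diequatorial fusion to ring D puts the C9 methyl axial on the β face, and gives the 6-oxo-Δ7 enone directly; C7 is blocked and O-alkylation would need an eight-membered ring.

Step 18
Reactants: 26 7-bromo enone
Product: 27 pentacyclic enone alcohol
Conditions: Bu3SnH, Pd(PPh3)4 (5 mol %), THF, 20 °C
Reagents that add atoms: none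
Why: Palladium-catalysed hydrostannolysis is a standard reduction of a vinylic bromide and removes the blocking group from C7.

Step 19
Reactants: 27 enone alcohol
Product: 28 21-ketone (2,3-di-O-methyl ether)
Conditions: Dess–Martin periodinane, NaHCO3, CH2Cl2, 20 °C
Reagents that add atoms: none
Why: Oxidation of the secondary alcohol gives the β-keto ester, which cannot epimerise because C20 is quaternary.

Step 20
Reactants: 28 dimethyl ether
Product: 29 catechol (21-oxo-6-oxopristimerol)
Conditions: BBr3, CH2Cl2, −78 → 0 °C
Reagents that add atoms: none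
Why: Boron tribromide cleaves both aryl methyl ethers, while the hindered methyl ester and the ketones should survive at low temperature.

Step 21
Reactants: 29 catechol; 30 tingenone
Product: 32 target CNP0172265.1, via ortho-quinone 31 (not isolated)
Conditions: DDQ (1.0 equiv), 1,4-dioxane, 20 °C; then 30 (1.0 equiv), 20 °C
Reagents that add atoms: none
Why: The catechol is oxidised to the ortho-quinone, whose O=C–C=O unit should add as a heterodiene across the electron-rich enol C3′=C4′ bond of tingenone (inverse-demand hetero-Diels–Alder reaction), with C4′ bonding to O3 because that leaves the C2 oxygen conjugated with the C6 carbonyl, and on the α face away from the 9′β-methyl to give the cis-fused dioxane with 3′β-OH and 4′β-methyl.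

Compound list
1 | methyl 2-methyl-3-oxopropanoate | COC(=O)C(C)C=O | starting material
2 | but-3-en-2-one | CC(=O)C=C | starting material
3 | Michael adduct, methyl (S)-2-formyl-2-methyl-5-oxohexanoate | COC(=O)[C@@](C=O)(C)CCC(C)=O | intermediate
4 | ring E ketol, methyl (1S,2R)-2-hydroxy-1-methyl-4-oxocyclohexane-1-carboxylate (OH cis to CO2Me) | COC(=O)[C@@]1(C)CCC(=O)C[C@H]1O | intermediate
5 | methyl (1S,2R)-1-methyl-4-oxo-2-(triethylsilyloxy)cyclohexane-1-carboxylate | COC(=O)[C@@]1(C)CCC(=O)C[C@H]1O[Si](CC)(CC)CC | intermediate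
6 | methyl (1S,6R)-1-methyl-6-(triethylsilyloxy)-4-(trifluoromethanesulfonyloxy)cyclohex-3-ene-1-carboxylate | COC(=O)[C@@]1(C)CC=C(OS(=O)(=O)C(F)(F)F)C[C@H]1O[Si](CC)(CC)CC | intermediate
7 | ethoxydiene, methyl (1S,6R)-4-(1-ethoxyvinyl)-1-methyl-6-(triethylsilyloxy)cyclohex-3-ene-1-carboxylate | COC(=O)[C@@]1(C)CC=C(C(=C)OCC)C[C@H]1O[Si](CC)(CC)CC | intermediate
8 | hydroxy enone, methyl (1S,6R)-4-acetyl-6-hydroxy-1-methylcyclohex-3-ene-1-carboxylate | COC(=O)[C@@]1(C)CC=C(C(C)=O)C[C@H]1O | intermediate
9 | 3-acetyldihydrofuran-2(3H)-one | CC(=O)C1CCOC1=O | starting material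
10 | (Z)-1-(2-oxodihydrofuran-3(2H)-ylidene)ethyl trifluoromethanesulfonate | C\C(OS(=O)(=O)C(F)(F)F)=C1/CCOC1=O | intermediate
11 | (Z)-3-(pent-3-yn-2-ylidene)dihydrofuran-2(3H)-one | C\C(C#CC)=C1/CCOC1=O | intermediate
12 | lactol, (Z)-3-(pent-3-yn-2-ylidene)tetrahydrofuran-2-ol (both anomers) | C\C(C#CC)=C1/CCOC1O | intermediate
13 | mixed acetal, methyl (1S,6R)-4-acetyl-1-methyl-6-{[(Z)-3-(pent-3-yn-2-ylidene)tetrahydrofuran-2-yl]oxy}cyclohex-3-ene-1-carboxylate (acetal epimers) | COC(=O)[C@@]1(C)CC=C(C(C)=O)C[C@H]1OC1OCC\C1=C(/C)C#CC | intermediate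
14 | silyl dienol ether of 13, 4-[1-(tert-butyldimethylsilyloxy)vinyl] analogue | COC(=O)[C@@]1(C)CC=C(C(=C)O[Si](C)(C)C(C)(C)C)C[C@H]1OC1OCC\C1=C(/C)C#CC | intermediate
15 | tethered oxocarbenium triflate (O21=C27 cation, O11 trimethylsilyl ether, (Z)-C13=C14) | COC(=O)[C@@]1(C)CC=C(C(=C)O[Si](C)(C)C(C)(C)C)C[C@H]1[O+]=C/C(CCO[Si](C)(C)C)=C(/C)C#CC.[O-]S(=O)(=O)C(F)(F)F | intermediate
16 | cage acetal: D/E bicycle with C16=C17 silyl enol ether; C27 (α on C13) bonded to O21 (α bridge over ring E) and to O11 (tetrahydrofuran with C11, C12); 14β-methyl, 14α-prop-1-ynyl, 18β-H, 20α-CO2Me, 20β-methyl | COC(=O)[C@@]1(C)C[C@@H]2C3=C(O[Si](C)(C)C(C)(C)C)C[C@](C)(C#CC)[C@]2(CCO4)[C@@H]4O[C@@H]1C3 | intermediate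
17 | methylated cage ketone: as 16 but 16-oxo and 17β-methyl | COC(=O)[C@@]1(C)C[C@@H]2[C@@]3(C)C(=O)C[C@](C)(C#CC)[C@]2(CCO4)[C@@H]4O[C@@H]1C3 | intermediate
18 | keto lactol: 16-oxo D/E bicycle, 17β-methyl, 18β-H, 21α-OH, 13-spiro 2-hydroxytetrahydrofuran (C27 α, C12 β; both anomers), 14β-methyl, 14α-prop-1-ynyl | COC(=O)[C@]1(C)[C@H](O)C[C@]2(C)C(=O)C[C@](C)(C#CC)[C@@]3(CCOC3O)[C@@H]2C1 | intermediate
19 | bis(tosylhydrazone) at C16 and C27, free 11-OH and 21α-OH | COC(=O)[C@]1(C)[C@H](O)C[C@]2(C)C(=NNS(=O)(=O)c3ccc(C)cc3)C[C@](C)(C#CC)[C@](CCO)(C=NNS(=O)(=O)c3ccc(C)cc3)[C@@H]2C1 | intermediate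
20 | diol ester: D/E decalin, 13α-methyl, 13β-(2-hydroxyethyl), 14β-methyl, 14α-prop-1-ynyl, 17β-methyl, 18β-H, 20β-methyl, 20α-CO2Me, 21α-OH | COC(=O)[C@]1(C)[C@H](O)C[C@]2(C)CC[C@](C)(C#CC)[C@](CCO)(C)[C@@H]2C1 | intermediate
21 | 3,4-dimethoxy-2-methylbenzoic acid | Cc1c(C(=O)O)ccc(OC)c1OC | starting material
22 | 3,4-dimethoxy-2-methylbenzoyl chloride | Cc1c(C(=O)Cl)ccc(OC)c1OC | intermediate
23 | 1-(3,4-dimethoxy-2-methylphenyl)-2-[dimethyl(oxo)-λ6-sulfanylidene]ethan-1-one | Cc1c(C(=O)C=S(C)(C)=O)ccc(OC)c1OC | intermediate
24 | naphthol: as 20 with the propynyl group replaced by 4-hydroxy-6,7-dimethoxy-1,5-dimethylnaphthalen-2-yl | COC(=O)[C@]1(C)[C@H](O)C[C@]2(C)CC[C@](C)(c3cc(O)c4c(C)c(OC)c(OC)cc4c3C)[C@](CCO)(C)[C@@H]2C1 | intermediate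
25 | dibromide: 3-bromo-4-hydroxy-naphthyl analogue of 24 with 13β-(2-bromoethyl) | COC(=O)[C@]1(C)[C@H](O)C[C@]2(C)CC[C@](C)(c3c(Br)c(O)c4c(C)c(OC)c(OC)cc4c3C)[C@](CCBr)(C)[C@@H]2C1 | intermediate
26 | methyl 7-bromo-21α-hydroxy-2,3-dimethoxy-6-oxo-24-nor-D:A-friedooleana-1,3,5(10),7-tetraen-29-oate | COC(=O)[C@@]1(C)C[C@@H]2[C@@](C)(CC[C@]3(C)C4=C(Br)C(=O)c5c(cc(OC)c(OC)c5C)[C@]4(C)CC[C@@]23C)C[C@H]1O | intermediate
27 | methyl 21α-hydroxy-2,3-dimethoxy-6-oxo-24-nor-D:A-friedooleana-1,3,5(10),7-tetraen-29-oate | COC(=O)[C@@]1(C)C[C@@H]2[C@@](C)(CC[C@]3(C)C4=CC(=O)c5c(cc(OC)c(OC)c5C)[C@]4(C)CC[C@@]23C)C[C@H]1O | intermediate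
28 | methyl 2,3-dimethoxy-6,21-dioxo-24-nor-D:A-friedooleana-1,3,5(10),7-tetraen-29-oate | COC(=O)[C@@]1(C)C[C@@H]2[C@@](C)(CC[C@]3(C)C4=CC(=O)c5c(cc(OC)c(OC)c5C)[C@]4(C)CC[C@@]23C)CC1=O | intermediate
29 | catechol, methyl 2,3-dihydroxy-6,21-dioxo-24-nor-D:A-friedooleana-1,3,5(10),7-tetraen-29-oate | COC(=O)[C@@]1(C)C[C@@H]2[C@@](C)(CC[C@]3(C)C4=CC(=O)c5c(cc(O)c(O)c5C)[C@]4(C)CC[C@@]23C)CC1=O | intermediate
30 | tingenone | CC1=C(O)C(=O)C=C2C1=CC=C3[C@@]2(C)CC[C@@]4(C)[C@@H]5C[C@@H](C)C(=O)C[C@]5(C)CC[C@]34C | starting material
31 | ortho-quinone, methyl 2,3,6,21-tetraoxo-24-nor-D:A-friedooleana-1(10),4,7-trien-29-oate | COC(=O)[C@@]1(C)C[C@@H]2[C@@](C)(CC[C@]3(C)C4=CC(=O)C5=C(C)C(=O)C(=O)C=C5[C@]4(C)CC[C@@]23C)CC1=O | intermediate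
32 | CNP0172265.1 (dioxane-bridged dimer; O3–C4′ and O2–C3′ on the α face, 3′β-OH, 4′β-methyl) | COC(=O)[C@@]1(C)C[C@@H]2[C@@](C)(CC[C@]3(C)C4=CC(=O)c5c(cc6c(c5C)O[C@@]5(C)C7=CC=C8[C@@](C)(CC[C@@]9(C)[C@@H]%10C[C@@H](C)C(=O)C[C@]%10(C)CC[C@]89C)C7=CC(=O)[C@@]5(O)O6)[C@]4(C)CC[C@@]23C)CC1=O | target

Total step count: 21. Longest linear sequence: 17 steps (steps 1–4, 8–13 and 15–21).

Steps most likely to fail

Step 10. The acid-labile mixed acetal may ionise along the untethered cyclic oxocarbenium path, or the cation may lose a proton or rotate about C13–C14 before it cyclises, which would erode conversion and the C14 configuration. The fallback replaces the cationic acetal tether by a neutral, aluminium-templated Diels–Alder reaction and sets out from 8. Dianion formation (LiN(iPr)2, 2.1 equiv) and silylation of the enolate oxygen only (tBuMe2SiCl, 1 equiv, −78 °C) would give the hydroxy silyloxydiene F1. With Me2AlCl its aluminium alkoxide should bind the carbonyl of lactone 11 and deliver it to the α face with the carbonyl endo, forming both ring D bonds in one step to give the spiro-lactone adduct F2. Reduction with iBu2AlH at −78 °C (enol ether intact) would give the lactol F3, and PPTS would close the lactol onto the C21 hydroxyl, returning to the route at 16.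

Step 15. Insertion of the very hindered tertiary-alkyl/methyl alkyne into the rhodacycle may be slow or occur with the opposite orientation. The fallback sets out from 20 and uses a palladium-catalysed carboannulation with 1-(6-bromo-3,4-dimethoxy-2-methylphenyl)ethan-1-one (Pd(OAc)2, tri-tert-butylphosphine, NaOtBu, toluene, 100 °C): oxidative addition, aryl-palladation of the alkyne at the methyl-bearing carbon, intramolecular α-alkenylation of the ketone enolate and tautomerisation. It comes back to the route directly at 24 and makes no new isolated compound; the process to watch there is competing addition of the vinylpalladium to the carbonyl group.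

Step 17. C-Alkylation at the substituted C9 may be slower than intermolecular or oxygen alkylation, or may pass through a boat-like transition state that places the C9 methyl on the α face. The fallback changes the nucleophile from a naphthoxide to a neutral arene and sets out from 25: selective silylation of the naphthol (tBuMe2SiCl, imidazole) would give the silyl ether F4; AgOTf with 2,6-di-tert-butylpyridine in CH2Cl2 should then ionise the primary bromide and induce ipso-Friedel–Crafts attack of C9 (para to the silyloxy group, C7 still blocked) with loss of the silyl group, returning to the route at 26.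

Further compounds
F1 | step 10 | methyl (1S,6R)-4-[1-(tert-butyldimethylsilyloxy)vinyl]-6-hydroxy-1-methylcyclohex-3-ene-1-carboxylate | COC(=O)[C@@]1(C)CC=C(C(=C)O[Si](C)(C)C(C)(C)C)C[C@H]1O
F2 | step 10 | spiro-lactone adduct: D/E bicycle with C16=C17 silyl enol ether, 13-spiro γ-lactone (C27 carbonyl α, C12 β), 14β-methyl, 14α-prop-1-ynyl, 18β-H, 21α-OH | COC(=O)[C@@]1(C)C[C@@H]2C(=C(O[Si](C)(C)C(C)(C)C)C[C@](C)(C#CC)[C@@]23CCOC3=O)C[C@H]1O
F3 | step 10 | lactol of F2 (C27 hemiacetal, both anomers) | COC(=O)[C@@]1(C)C[C@@H]2C(=C(O[Si](C)(C)C(C)(C)C)C[C@](C)(C#CC)[C@@]23CCOC3O)C[C@H]1O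
F0 | step 15 | none | none
F4 | step 17 | tert-butyldimethylsilyl ether of the naphthol oxygen of 25 | COC(=O)[C@]1(C)[C@H](O)C[C@]2(C)CC[C@](C)(c3c(Br)c(O[Si](C)(C)C(C)(C)C)c4c(C)c(OC)c(OC)cc4c3C)[C@](CCBr)(C)[C@@H]2C1
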